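**Plan**
1. Numbering: decalin as in drimanes (C1–C10, C11 on C9); then C12, the dioxane carbons C13–C16, and the ester α-carbon C17.
2. Retrosynthesis: cut C12–C13 (alkynyl group onto a peroxycarbenium ion), then C6–C7 and C9–C10 of ring B, then O–C13 and O–C16 of the dioxane.
3. Enabling feature: ring B holds the C7=C8 alkene between allylic C6H2 and C9, which sits next to quaternary C10. C6–C5=C10 of ring A is therefore one β-cyclogeranyl allyl cation, and C7=C8(CH3)–C9–C11 is one 2-methylallyl (isoprene) unit.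
4. Forward: ring A is bought. Ring B is closed in one flask by allylsilane allylation (C6–C7) followed by superacid cation–olefin cyclisation (C9–C10). The 1,2-dioxane is built separately and joined last at C13, then the alkyne is reduced with diimide.
5. Stereochemistry: C5, C9 and C10 are set relative to each other by the chair cyclisation of the E-alkene; the absolute sense comes from a lipase resolution of drimenol. C17 and C16 come from an Evans syn-aldol with SN2 inversion at C16. C13 comes from axial attack on the peroxycarbenium ion.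

Key step: step 6

Remark: β-cyclocitral, methyl 3-methylbut-2-enoate, ethyl 4-methylpent-4-enoate and (S)-4-benzyl-3-propionyl-1,3-oxazolidin-2-one are taken as commercial. Compounds 5–7 are used as racemates because their silicon-bearing stereocenter disappears in step 6.

**Route**

Step 1
Reactants: 1 β-cyclocitral (2,6,6-trimethylcyclohex-1-ene-1-carbaldehyde)
Product: 2 β-cyclogeraniol
Conditions: NaBH4, MeOH, 0 °C
Reagents that add atoms: none
Why: Borohydride 1,2-reduction of the hindered enal should give the allylic alcohol; no stereocenter is formed.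

Step 2
Reactants: 2 β-cyclogeraniol
Product: 3 β-cyclogeranyl acetate
Conditions: Ac2O, pyridine, DMAP (cat.), CH2Cl2, 0 °C → rt
Reagents that add atoms: acetic anhydride CC(=O)OC(C)=O
Why: DMAP-catalysed acetylation should give the ionisable allylic acetate needed as the allyl cation precursor.

Step 3
Reactants: 4 methyl 3-methylbut-2-enoate
Product: 5 methyl 3-methyl-2-[methyl(diphenyl)silyl]but-3-enoate (racemic)
Conditions: LiN(i-Pr)2, THF, −78 °C; then Ph2MeSiCl, −78 → 0 °C
Reagents that add atoms: chloro(methyl)diphenylsilane C[Si](Cl)(c1ccccc1)c1ccccc1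
Why: γ-Deprotonation gives the lithium dienolate, which diarylalkylchlorosilanes silylate on the α-carbon (deconjugative C-silylation); the new stereocenter is racemic and is lost in step 6.

Step 4
Reactants: 5 methyl 3-methyl-2-[methyl(diphenyl)silyl]but-3-enoate
Product: 6 3-methyl-2-[methyl(diphenyl)silyl]but-3-en-1-ol (racemic)
Conditions: LiAlH4, Et2O, −78 → 0 °C; cold Na2SO4·10H2O quench
Reagents that add atoms: none
Why: Hydride reduction of the ester should give the β-hydroxysilane, kept cold and neutral to avoid Peterson elimination.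

Step 5
Reactants: 6 3-methyl-2-[methyl(diphenyl)silyl]but-3-en-1-ol
Product: 7 triethyl{[3-methyl-2-(methyldiphenylsilyl)but-3-en-1-yl]oxy}silane (racemic)
Conditions: Et3SiCl, imidazole, CH2Cl2, 0 °C
Reagents that add atoms: chlorotriethylsilane CC[Si](Cl)(CC)CC
Why: Standard silylation protects the primary alcohol as an ether that ionises poorly and is removed in the acidic work-up of step 6.

Step 6
Reactants: 3 β-cyclogeranyl acetate; 7 triethyl{[3-methyl-2-(methyldiphenylsilyl)but-3-en-1-yl]oxy}silane
Product: 9 (±)-drimenol, via monocyclofarnesyl triethylsilyl ether 8 (not isolated)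
Conditions: Me3SiOTf (0.2 equiv), CH2Cl2, −78 °C; then 2-nitropropane, FSO3H (6 equiv), −78 °C; Et3N/MeOH quench, aq NaHCO3, then 1 M HCl work-up
Reagents that add atoms: none
Why: Me3SiOTf ionises 3 to the β-cyclogeranyl allyl cation, whose unhindered primary terminus C6 is attacked by the CH2 terminus (C7) of the 2-methylallylsilane 7 in a Hosomi–Sakurai SE2' allylation, and anti attack through the conformer with the C9–H bond eclipsing the alkene gives the E-configured ether 8 (C6–C7 formed). FSO3H then protonates the tetrasubstituted C5=C10 alkene of ring A at C5, and the tertiary C10 cation is captured by C9 of the E-alkene in a 6-endo-trig cation–olefin cyclisation through a chair transition state that closes ring B (C9–C10), the C8 cation losing the axial H7 to leave the C7=C8 alkene. The closest known reaction types are the Lewis-acid allylation of allylic acetates with allylsilanes and the superacid cyclisation of (E,E)-farnesyl and monocyclofarnesyl derivatives to drimenyl compounds. C5 is set by protonation followed by chair closure to the trans-fused decalin, C10 by the chair (axial methyl) and C9 by the E geometry of the alkene (equatorial CH2O group), so the three centres are fixed relative to each other only and 9 is racemic. The step needs C6 rather than C10 attack on the allyl cation (secured by the steric difference between the termini), E geometry in 8 (secured by the anti-SE2' pathway) and loss of H7 rather than H9 or a methyl proton at the end (expected under kinetic control at −78 °C).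

Step 7
Reactants: 9 (±)-drimenol
Product: 10 (1R,4aR,8aR)-drimenol (ent-drimenol)
Conditions: Amano lipase PS (Burkholderia cepacia lipase), vinyl acetate, t-BuOMe, 30 °C, run beyond half conversion; chromatography
Reagents that add atoms: none
Why: Lipase-catalysed enantioselective acetylation (kinetic resolution) of the primary alcohol next to C9 should, by analogy with the exocyclic isomer albicanol, acetylate the (1S,4aS,8aS) enantiomer and leave 10 as the unreacted alcohol; no new stereocenter is made.

Step 8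
Reactants: 10 (1R,4aR,8aR)-drimenol
Product: 11 (1R,4aR,8aR)-drim-7-en-11-al (ent-drimenal)
Conditions: Dess–Martin periodinane, NaHCO3, CH2Cl2, 0 °C
Reagents that add atoms: none
Why: Buffered Dess–Martin oxidation gives the β,γ-unsaturated aldehyde under conditions that should neither epimerise C9 nor move the alkene into conjugation.

Step 9
Reactants: 11 (1R,4aR,8aR)-drim-7-en-11-al
Product: 12 (1R,4aR,8aR)-1-(2,2-dibromoethenyl)-2,5,5,8a-tetramethyl-1,4,4a,5,6,7,8,8a-octahydronaphthalene
Conditions: CBr4, PPh3, CH2Cl2, 0 °C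
Reagents that add atoms: carbon tetrabromide BrC(Br)(Br)Br
Why: Corey–Fuchs dibromo-olefination (Wittig-type) adds C12 under non-basic conditions, so the enolisable C9 stereocenter should be retained.

Step 10
Reactants: 12 the dibromoalkene
Product: 14 potassium trifluoro{[(1R,4aR,8aR)-2,5,5,8a-tetramethyl-1,4,4a,5,6,7,8,8a-octahydronaphthalen-1-yl]ethynyl}borate, via lithium acetylide 13 (not isolated)
Conditions: n-BuLi (2.1 equiv), THF, −78 °C; B(OMe)3, −78 → −20 °C; aq KHF2
Reagents that add atoms: trimethyl borate COB(OC)OC; potassium hydrogen difluoride [K+].[F-].F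
Why: Second stage of the Corey–Fuchs reaction (lithium–bromine exchange and Fritsch–Buttenberg–Wiechell shift) gives the lithium acetylide, which is trapped as the bench-stable alkynyltrifluoroborate; no stereocenter is touched.

Step 11
Reactants: 15 ethyl 4-methylpent-4-enoate
Product: 16 4-methylpent-4-enal
Conditions: i-Bu2AlH, CH2Cl2, −78 °C
Reagents that add atoms: none
Why: Low-temperature partial reduction of the ester stops at the aldehyde through the stable tetrahedral aluminate.

Step 12
Reactants: 16 4-methylpent-4-enal; 17 (S)-4-benzyl-3-propionyl-1,3-oxazolidin-2-one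
Product: 18 (4S)-4-benzyl-3-[(2S,3R)-3-hydroxy-2,6-dimethylhept-6-enoyl]-1,3-oxazolidin-2-one
Conditions: Bu2BOTf, i-Pr2NEt, CH2Cl2, −78 → 0 °C; then 16, −78 → 0 °C; pH 7 buffer, MeOH, 30% H2O2
Reagents that add atoms: none
Why: Evans syn-aldol through the Z-boron enolate and a Zimmerman–Traxler chair, in which the (S)-benzyl auxiliary sets C17 (2S) and C16 (3R).

Step 13
Reactants: 18 the aldol adduct
Product: 19 (2R,3R)-2,6-dimethylhept-6-ene-1,3-diol
Conditions: LiBH4, MeOH (1 equiv), Et2O, 0 °C
Reagents that add atoms: none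
Why: Reductive removal of the auxiliary gives the 1,3-diol, so that no carbonyl remains β to C16 during the later substitution.

Step 14
Reactants: 19 the diol
Product: 20 (2R,3R)-1-[(tert-butyldiphenylsilyl)oxy]-2,6-dimethylhept-6-en-3-ol
Conditions: t-BuPh2SiCl, imidazole, CH2Cl2, 0 °C
Reagents that add atoms: tert-butyl(chloro)diphenylsilane CC(C)(C)[Si](Cl)(c1ccccc1)c1ccccc1
Why: The bulky silyl chloride should react selectively at the primary hydroxyl.

Step 15
Reactants: 20 the silyl ether alcohol
Product: 22 tert-butyl({(2R,3S)-3-[(2-methoxypropan-2-yl)peroxy]-2,6-dimethylhept-6-en-1-yl}oxy)diphenylsilane, via triflate 21 (not isolated)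
Conditions: Tf2O, 2,6-lutidine, CH2Cl2, −78 °C; then KOt-Bu, 2-methoxyprop-2-yl hydroperoxide, THF, −78 → 0 °C
Reagents that add atoms: 2-methoxyprop-2-yl hydroperoxide COC(C)(C)OO
Why: SN2 alkylation of the potassium salt of a protected hydroperoxide by the secondary triflate inverts C16 and so gives the anti C16–O/C17–CH3 relationship of the target.

Step 16
Reactants: 22 the peroxyketal alkene
Product: 23 (5S,6R)-7-[(tert-butyldiphenylsilyl)oxy]-5-[(2-methoxypropan-2-yl)peroxy]-6-methylheptan-2-one
Conditions: O3, CH2Cl2, −78 °C; then Me2S, −78 °C → rt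
Reagents that add atoms: ozone [O-][O+]=O
Why: Ozonolysis of the 1,1-disubstituted alkene unmasks the C13 methyl ketone; dialkyl peroxides tolerate ozone and Me2S.

Step 17
Reactants: 23 the keto peroxyketal
Product: 25 tert-butyl{(2R)-2-[(3S,6RS)-6-methoxy-6-methyl-1,2-dioxan-3-yl]propoxy}diphenylsilane, via hydroperoxy ketone 24 (not isolated)
Conditions: TsOH·H2O (cat.), MeOH, 0 °C → rt
Reagents that add atoms: methanol CO
Why: Acid methanolysis frees the hydroperoxide, which closes onto the ketone to the six-membered peroxyhemiketal and is ketalised to the 3-methoxy-1,2-dioxane; both C13 epimers are carried on because C13 is re-formed in step 21.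

Step 18
Reactants: 25 the silyl-protected methoxydioxane
Product: 26 (2R)-2-[(3S,6RS)-6-methoxy-6-methyl-1,2-dioxan-3-yl]propan-1-ol
Conditions: Bu4NF, THF, 0 °C
Reagents that add atoms: none
Why: Fluoride desilylation, which the peroxyketal should tolerate.

Step 19
Reactants: 26 the primary alcohol
Product: 27 (2S)-2-[(3S,6RS)-6-methoxy-6-methyl-1,2-dioxan-3-yl]propanoic acid
Conditions: TEMPO (cat.), PhI(OAc)2, MeCN/H2O, rt
Reagents that add atoms: water O
Why: Nitroxyl-catalysed oxidation takes the alcohol through the aldehyde hydrate to the acid under near-neutral conditions that should spare the O–O bond and the C17 stereocenter.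

Step 20
Reactants: 27 the acid
Product: 28 methyl (2S)-2-[(3S,6RS)-6-methoxy-6-methyl-1,2-dioxan-3-yl]propanoate
Conditions: Me3SiCHN2, MeOH/toluene, 0 °C
Reagents that add atoms: trimethylsilyldiazomethane C[Si](C)(C)C=[N+]=[N-]
Why: Diazoalkane esterification without base avoids β-elimination of the peroxide and epimerisation at C17.

Step 21
Reactants: 14 the potassium alkynyltrifluoroborate; 28 the methoxydioxane ester
Product: 29 methyl (2S)-2-[(3S,6R)-6-methyl-6-{[(1R,4aR,8aR)-2,5,5,8a-tetramethyl-1,4,4a,5,6,7,8,8a-octahydronaphthalen-1-yl]ethynyl}-1,2-dioxan-3-yl]propanoate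
Conditions: BF3·OEt2 (2.5 equiv), CH2Cl2/MeCN, −78 → −30 °C
Reagents that add atoms: none
Why: Proposed new method: BF3 abstracts fluoride from 14 to give the alkynyldifluoroborane, which ionises the peroxyketal 28 to the six-membered peroxycarbenium ion at C13 and delivers the alkynyl group to it; the closest known reaction types are the Lewis-acid substitution of 3-alkoxy-1,2-dioxanes by allylsilanes and silyl enol ethers through peroxycarbenium ions and the BF3-mediated coupling of O,O-acetals with potassium alkynyltrifluoroborates, and attack along the axial trajectory on the half-chair ion whose C16 side chain is pseudo-equatorial should place the alkynyl group axial and cis to that side chain, which sets C13 as in the target.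

Step 22
Reactants: 29 the alkynyl dioxane
Product: 30 CNP0124238.1, methyl (2S)-2-[(3S,6S)-6-methyl-6-{2-[(1R,4aR,8aR)-2,5,5,8a-tetramethyl-1,4,4a,5,6,7,8,8a-octahydronaphthalen-1-yl]ethyl}-1,2-dioxan-3-yl]propanoate
Conditions: KO2CN=NCO2K (excess, in portions), AcOH, MeOH/CH2Cl2, 0 °C → rt
Reagents that add atoms: none
Why: Diimide reduction transfers hydrogen twice to the alkyne by concerted syn delivery and should leave the O–O bond, the ester and the hindered trisubstituted C7=C8 alkene untouched; no stereocenter changes.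

**Compound list**
1 | β-cyclocitral (2,6,6-trimethylcyclohex-1-ene-1-carbaldehyde) | CC1=C(C=O)C(C)(C)CCC1 | starting material
2 | β-cyclogeraniol, (2,6,6-trimethylcyclohex-1-en-1-yl)methanol | CC1=C(CO)C(C)(C)CCC1 | intermediate
3 | β-cyclogeranyl acetate | CC1=C(COC(C)=O)C(C)(C)CCC1 | intermediate
4 | methyl 3-methylbut-2-enoate | COC(=O)C=C(C)C | starting material
5 | methyl 3-methyl-2-[methyl(diphenyl)silyl]but-3-enoate (racemic) | COC(=O)C(C(C)=C)[Si](C)(c1ccccc1)c1ccccc1 | intermediate
6 | 3-methyl-2-[methyl(diphenyl)silyl]but-3-en-1-ol (racemic) | OCC(C(C)=C)[Si](C)(c1ccccc1)c1ccccc1 | intermediate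
7 | triethyl{[3-methyl-2-(methyldiphenylsilyl)but-3-en-1-yl]oxy}silane (racemic) | CC[Si](CC)(CC)OCC(C(C)=C)[Si](C)(c1ccccc1)c1ccccc1 | intermediate
8 | triethyl{[(2E)-3-methyl-5-(2,6,6-trimethylcyclohex-1-en-1-yl)pent-2-en-1-yl]oxy}silane | CC1=C(CC/C(C)=C/CO[Si](CC)(CC)CC)C(C)(C)CCC1 | intermediate (not isolated)
9 | (±)-drimenol, racemic [(1R*,4aR*,8aR*)-2,5,5,8a-tetramethyl-1,4,4a,5,6,7,8,8a-octahydronaphthalen-1-yl]methanol | OC[C@@H]1C(C)=CC[C@@H]2C(C)(C)CCC[C@@]12C.OC[C@H]1C(C)=CC[C@H]2C(C)(C)CCC[C@]12C | intermediate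
10 | (1R,4aR,8aR)-drimenol (ent-drimenol) | OC[C@@H]1C(C)=CC[C@@H]2C(C)(C)CCC[C@@]12C | intermediate
11 | (1R,4aR,8aR)-2,5,5,8a-tetramethyl-1,4,4a,5,6,7,8,8a-octahydronaphthalene-1-carbaldehyde (ent-drimenal) | O=C[C@@H]1C(C)=CC[C@@H]2C(C)(C)CCC[C@@]12C | intermediate
12 | (1R,4aR,8aR)-1-(2,2-dibromoethenyl)-2,5,5,8a-tetramethyl-1,4,4a,5,6,7,8,8a-octahydronaphthalene | BrC(Br)=C[C@@H]1C(C)=CC[C@@H]2C(C)(C)CCC[C@@]12C | intermediate
13 | lithium acetylide of (1R,4aR,8aR)-1-ethynyl-2,5,5,8a-tetramethyl-1,4,4a,5,6,7,8,8a-octahydronaphthalene | [Li]C#C[C@@H]1C(C)=CC[C@@H]2C(C)(C)CCC[C@@]12C | intermediate (not isolated)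
14 | potassium trifluoro{[(1R,4aR,8aR)-2,5,5,8a-tetramethyl-1,4,4a,5,6,7,8,8a-octahydronaphthalen-1-yl]ethynyl}borate | [K+].F[B-](F)(F)C#C[C@@H]1C(C)=CC[C@@H]2C(C)(C)CCC[C@@]12C | intermediate
15 | ethyl 4-methylpent-4-enoate | CCOC(=O)CCC(C)=C | starting material
16 | 4-methylpent-4-enal | O=CCCC(C)=C | intermediate
17 | (S)-4-benzyl-3-propionyl-1,3-oxazolidin-2-one | CCC(=O)N1C(=O)OC[C@@H]1Cc1ccccc1 | starting material
18 | (4S)-4-benzyl-3-[(2S,3R)-3-hydroxy-2,6-dimethylhept-6-enoyl]-1,3-oxazolidin-2-one | C[C@@H]([C@H](O)CCC(C)=C)C(=O)N1C(=O)OC[C@@H]1Cc1ccccc1 | intermediate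
19 | (2R,3R)-2,6-dimethylhept-6-ene-1,3-diol | C[C@@H]([C@H](O)CCC(C)=C)CO | intermediate
20 | (2R,3R)-1-[(tert-butyldiphenylsilyl)oxy]-2,6-dimethylhept-6-en-3-ol | C[C@@H]([C@H](O)CCC(C)=C)CO[Si](c1ccccc1)(c1ccccc1)C(C)(C)C | intermediate
21 | (2R,3R)-1-[(tert-butyldiphenylsilyl)oxy]-2,6-dimethylhept-6-en-3-yl trifluoromethanesulfonate | C[C@@H]([C@H](OS(=O)(=O)C(F)(F)F)CCC(C)=C)CO[Si](c1ccccc1)(c1ccccc1)C(C)(C)C | intermediate (not isolated)
22 | tert-butyl({(2R,3S)-3-[(2-methoxypropan-2-yl)peroxy]-2,6-dimethylhept-6-en-1-yl}oxy)diphenylsilane | C[C@@H]([C@@H](OOC(C)(C)OC)CCC(C)=C)CO[Si](c1ccccc1)(c1ccccc1)C(C)(C)C | intermediate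
23 | (5S,6R)-7-[(tert-butyldiphenylsilyl)oxy]-5-[(2-methoxypropan-2-yl)peroxy]-6-methylheptan-2-one | C[C@@H]([C@@H](OOC(C)(C)OC)CCC(C)=O)CO[Si](c1ccccc1)(c1ccccc1)C(C)(C)C | intermediate
24 | (5S,6R)-7-[(tert-butyldiphenylsilyl)oxy]-5-hydroperoxy-6-methylheptan-2-one | C[C@@H]([C@@H](OO)CCC(C)=O)CO[Si](c1ccccc1)(c1ccccc1)C(C)(C)C | intermediate (not isolated)
25 | tert-butyl{(2R)-2-[(3S,6RS)-6-methoxy-6-methyl-1,2-dioxan-3-yl]propoxy}diphenylsilane | C[C@@H]([C@@H]1CCC(C)(OC)OO1)CO[Si](c1ccccc1)(c1ccccc1)C(C)(C)C | intermediate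
26 | (2R)-2-[(3S,6RS)-6-methoxy-6-methyl-1,2-dioxan-3-yl]propan-1-ol | C[C@@H]([C@@H]1CCC(C)(OC)OO1)CO | intermediate
27 | (2S)-2-[(3S,6RS)-6-methoxy-6-methyl-1,2-dioxan-3-yl]propanoic acid | C[C@@H]([C@@H]1CCC(C)(OC)OO1)C(=O)O | intermediate
28 | methyl (2S)-2-[(3S,6RS)-6-methoxy-6-methyl-1,2-dioxan-3-yl]propanoate | COC(=O)[C@@H](C)[C@@H]1CCC(C)(OC)OO1 | intermediate
29 | methyl (2S)-2-[(3S,6R)-6-methyl-6-{[(1R,4aR,8aR)-2,5,5,8a-tetramethyl-1,4,4a,5,6,7,8,8a-octahydronaphthalen-1-yl]ethynyl}-1,2-dioxan-3-yl]propanoate | COC(=O)[C@@H](C)[C@@H]1CC[C@](C)(C#C[C@@H]2C(C)=CC[C@@H]3C(C)(C)CCC[C@@]23C)OO1 | intermediate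
30 | CNP0124238.1, methyl (2S)-2-[(3S,6S)-6-methyl-6-{2-[(1R,4aR,8aR)-2,5,5,8a-tetramethyl-1,4,4a,5,6,7,8,8a-octahydronaphthalen-1-yl]ethyl}-1,2-dioxan-3-yl]propanoate | COC(=O)[C@@H](C)[C@@H]1CC[C@](C)(CC[C@@H]2C(C)=CC[C@@H]3C(C)(C)CCC[C@@]23C)OO1 | target

**Count**
Total steps: 22. Longest linear sequence: 12 steps (steps 11–20, then 21 and 22).

**Steps most likely to fail**

Step 21. The ketone-derived peroxycarbenium ion may lose a proton to an enol perether or fragment by carbon-to-oxygen migration faster than the alkynyl group is transferred, or the transfer may show poor facial selectivity at C13. The fallback uses known chemistry, sets out from 12 and 23 and comes back at 29. Dibromoalkene 12 is converted with n-BuLi into the lithium acetylide and then, with CeCl3, into the chlorocerium acetylide, which is added to ketone 23 at −78 °C to give the tertiary propargylic alcohol F1 (both carbinol epimers). Camphorsulfonic acid in CH2Cl2 containing two equivalents of MeOH removes the methoxypropyl group and closes the ring by acid-catalysed substitution of the tertiary propargylic alcohol by the hydroperoxide, the classical route to acetylenic peroxides. Reversible ionisation should favour the isomer with the small alkynyl group axial, the silyl-protected alkynyl dioxane F2. Bu4NF then gives the alcohol F3, TEMPO with PhI(OAc)2 gives the acid F4, and Me3SiCHN2 gives 29.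

Step 6. The allylation may erode the alkene geometry (the Z isomer would lead to the C9 epimer), 7 may be protodesilylated before the C–C bond forms, or the final cation may lose the wrong proton. The fallback sets out from 2 and comes back at 9, forming the two bonds in separate steps. PBr3 converts 2 into β-cyclogeranyl bromide F5. The lithio derivative of tert-butyldimethyl{[(2E)-3-methyl-4-(phenylsulfonyl)but-2-en-1-yl]oxy}silane (n-BuLi, THF, −78 °C), in which the E-alkene is already fixed, is alkylated with F5 to give the sulfone F6. Reductive desulfonylation with PdCl2(dppp) (cat.) and LiBHEt3 gives the E-monocyclofarnesyl tert-butyldimethylsilyl ether F7, and FSO3H in 2-nitropropane at −78 °C cyclises it to 9.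

Step 15. The hindered secondary triflate may undergo elimination, or the remote alkene may participate, instead of clean substitution with inversion. The fallback sets out from 20 and comes back at 22, changing both the leaving group and the kind of oxygen nucleophile. MsCl and Et3N give the mesylate F8. Displacement by superoxide (KO2, 18-crown-6, DMF, 0 °C) should give the inverted hydroperoxide F9, which is protected with 2-methoxypropene and pyridinium p-toluenesulfonate to give 22.

Further compounds
F1 | step 21 | (6S,7R)-8-[(tert-butyldiphenylsilyl)oxy]-6-[(2-methoxypropan-2-yl)peroxy]-3,7-dimethyl-1-[(1R,4aR,8aR)-2,5,5,8a-tetramethyl-1,4,4a,5,6,7,8,8a-octahydronaphthalen-1-yl]oct-1-yn-3-ol (both C3 epimers) | C[C@@H]([C@@H](OOC(C)(C)OC)CCC(C)(O)C#C[C@@H]1C(C)=CC[C@@H]2C(C)(C)CCC[C@@]12C)CO[Si](c1ccccc1)(c1ccccc1)C(C)(C)C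
F2 | step 21 | tert-butyl{(2R)-2-[(3S,6R)-6-methyl-6-{[(1R,4aR,8aR)-2,5,5,8a-tetramethyl-1,4,4a,5,6,7,8,8a-octahydronaphthalen-1-yl]ethynyl}-1,2-dioxan-3-yl]propoxy}diphenylsilane | C[C@@H]([C@@H]1CC[C@](C)(C#C[C@@H]2C(C)=CC[C@@H]3C(C)(C)CCC[C@@]23C)OO1)CO[Si](c1ccccc1)(c1ccccc1)C(C)(C)C
F3 | step 21 | (2R)-2-[(3S,6R)-6-methyl-6-{[(1R,4aR,8aR)-2,5,5,8a-tetramethyl-1,4,4a,5,6,7,8,8a-octahydronaphthalen-1-yl]ethynyl}-1,2-dioxan-3-yl]propan-1-ol | C[C@@H]([C@@H]1CC[C@](C)(C#C[C@@H]2C(C)=CC[C@@H]3C(C)(C)CCC[C@@]23C)OO1)CO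
F4 | step 21 | (2S)-2-[(3S,6R)-6-methyl-6-{[(1R,4aR,8aR)-2,5,5,8a-tetramethyl-1,4,4a,5,6,7,8,8a-octahydronaphthalen-1-yl]ethynyl}-1,2-dioxan-3-yl]propanoic acid | C[C@@H]([C@@H]1CC[C@](C)(C#C[C@@H]2C(C)=CC[C@@H]3C(C)(C)CCC[C@@]23C)OO1)C(=O)O
F5 | step 6 | β-cyclogeranyl bromide, 2-(bromomethyl)-1,3,3-trimethylcyclohex-1-ene | CC1=C(CBr)C(C)(C)CCC1
F6 | step 6 | tert-butyldimethyl{[(2E)-3-methyl-4-(phenylsulfonyl)-5-(2,6,6-trimethylcyclohex-1-en-1-yl)pent-2-en-1-yl]oxy}silane (racemic) | CC1=C(CC(/C(C)=C/CO[Si](C)(C)C(C)(C)C)S(=O)(=O)c2ccccc2)C(C)(C)CCC1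
F7 | step 6 | tert-butyldimethyl{[(2E)-3-methyl-5-(2,6,6-trimethylcyclohex-1-en-1-yl)pent-2-en-1-yl]oxy}silane | CC1=C(CC/C(C)=C/CO[Si](C)(C)C(C)(C)C)C(C)(C)CCC1
F8 | step 15 | (2R,3R)-1-[(tert-butyldiphenylsilyl)oxy]-2,6-dimethylhept-6-en-3-yl methanesulfonate | C[C@@H]([C@H](OS(C)(=O)=O)CCC(C)=C)CO[Si](c1ccccc1)(c1ccccc1)C(C)(C)C
F9 | step 15 | tert-butyl{[(2R,3S)-3-hydroperoxy-2,6-dimethylhept-6-en-1-yl]oxy}diphenylsilane | C[C@@H]([C@@H](OO)CCC(C)=C)CO[Si](c1ccccc1)(c1ccccc1)C(C)(C)C
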